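**Retrosynthetic overview**
1. The only strategic disconnection is the ester C(=O)–O3 bond. The acyl half is 3,5-dihydroxy-4-methoxybenzoic acid (1), carried as its diacetate (2). The alcohol half is (−)-epicatechin (3), which supplies rings A, B and C and both stereocentres (2R,3R).
2. Key step: 2 → aroyl chloride (4) → N-aroyl-N′-methylimidazolium chloride (5), which acylates the lone aliphatic hydroxyl of unprotected 3 to give ester 6. The C3–O bond is never broken, so configuration is retained.
3. Last step: hydrazinolysis of the two aryl acetates (and of any stray phenolic aroyl ester) gives the target (7).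
4. No ring is formed in the route, and the flavan carries no protecting group at any stage.

Assumption: 1 and 3 are bought as catalogue compounds; 3 is the natural (2R,3R) enantiomer, which fixes the absolute configuration of the target.

**Step 1**
Reactants: 1 3,5-dihydroxy-4-methoxybenzoic acid (4-O-methylgallic acid)
Product: 2 3,5-diacetoxy-4-methoxybenzoic acid
Conditions: Ac2O (4 equiv), pyridine, 0 °C → rt, 4 h; then H2O, rt, 1 h; 1 M HCl work-up, crystallise from EtOAc/hexane
Reagents that add atoms: acetic anhydride, CC(=O)OC(C)=O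
Why: Einhorn-type O-acetylation (nucleophilic acyl substitution with pyridine as acyl-transfer base) caps both phenols so the carboxyl group can later be made into an acid chloride; the aqueous hold hydrolyses any mixed carboxylic–acetic anhydride while the aryl acetates survive; no stereocentre is involved.

**Step 2**
Reactants: 2 3,5-diacetoxy-4-methoxybenzoic acid; 3 (−)-epicatechin, (2R,3R)-2-(3,4-dihydroxyphenyl)-3,4-dihydro-2H-chromene-3,5,7-triol
Product: 6 (−)-epicatechin 3-O-(3,5-diacetoxy-4-methoxybenzoate), via aroyl chloride 4 (not isolated), via acylimidazolium chloride 5 (not isolated)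
Conditions: 2 (1.3 equiv), (COCl)2 (1.5 equiv), cat. DMF, CH2Cl2, 0 °C → rt, evaporate (toluene chase); 1-methylimidazole (1.25 equiv), MeCN, 0 °C, 15 min; then dried 3 (1.0 equiv) in MeCN/1,4-dioxane (2:1), 0 °C → rt, 16 h, Ar; water wash, silica chromatography
Reagents that add atoms: none
Why: Proposed new method: pKa-gated acyl-onium transfer to an unprotected polyphenol — 4 is converted completely into acylimidazolium salt 5 by slightly less than one equivalent of 1-methylimidazole, so no free base is ever present; the neutral aliphatic 3-OH (roughly three orders of magnitude more nucleophilic than a neutral phenol oxygen) adds to the acyl-onium carbon and the departing 1-methylimidazole takes up the proton, buffering the medium near pKa 7, below the phenol pKa values of 3 (about 8.7–9.5), so the phenoxide pathway that normally lets phenols win is shut off while the medium stays too weakly acidic to harm the flavan or the aryl acetates; the O–acyl bond forms without touching C3–O or C2, so the (2R,3R) configuration of 3 is retained and no new stereocentre arises; closest known reaction type: base-free or acid-mediated acylation of alcohols by acyl chlorides in the presence of phenols, and ester formation through N-acylimidazolium salts, neither shown as a stoichiometric pKa-matched carrier on an unprotected flavan-3-ol.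

**Step 3**
Reactants: 6 (−)-epicatechin 3-O-(3,5-diacetoxy-4-methoxybenzoate)
Product: 7 (−)-epicatechin 3-O-(4-O-methylgallate), (2R,3R)-2-(3,4-dihydroxyphenyl)-5,7-dihydroxy-3,4-dihydro-2H-chromen-3-yl 3,5-dihydroxy-4-methoxybenzoate
Conditions: N2H4·H2O (4 equiv), degassed THF/MeOH (1:1), 0 °C, 1 h, Ar; AcOH quench; Sephadex LH-20 (MeOH)
Reagents that add atoms: none
Why: Chemoselective hydrazinolysis (aminolysis of phenolic esters): aryl acetates, with a phenoxide leaving group, react at 0 °C within minutes, whereas the hindered secondary-alkyl ester of an electron-rich benzoic acid is inert under these conditions; any phenolic aroyl ester carried over from step 2 is cleaved as well, and both stereocentres are untouched (cold, brief and oxygen-free to avoid C2 epimerisation and catechol oxidation).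

**Compound list**
1 | 3,5-dihydroxy-4-methoxybenzoic acid (4-O-methylgallic acid) | COc1c(O)cc(C(=O)O)cc1O | starting material
2 | 3,5-diacetoxy-4-methoxybenzoic acid | COc1c(OC(C)=O)cc(C(=O)O)cc1OC(C)=O | intermediate
3 | (−)-epicatechin, (2R,3R)-2-(3,4-dihydroxyphenyl)-3,4-dihydro-2H-chromene-3,5,7-triol | O[C@@H]1Cc2c(O)cc(O)cc2O[C@@H]1c1ccc(O)c(O)c1 | starting material
4 | 3,5-diacetoxy-4-methoxybenzoyl chloride | COc1c(OC(C)=O)cc(C(Cl)=O)cc1OC(C)=O | intermediate
5 | 1-(3,5-diacetoxy-4-methoxybenzoyl)-3-methylimidazolium chloride | COc1c(OC(C)=O)cc(C(=O)[n+]2ccn(C)c2)cc1OC(C)=O.[Cl-] | intermediate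
6 | (2R,3R)-2-(3,4-dihydroxyphenyl)-5,7-dihydroxy-3,4-dihydro-2H-chromen-3-yl 3,5-diacetoxy-4-methoxybenzoate | COc1c(OC(C)=O)cc(C(=O)O[C@@H]2Cc3c(O)cc(O)cc3O[C@@H]2c2ccc(O)c(O)c2)cc1OC(C)=O | intermediate
7 | (2R,3R)-2-(3,4-dihydroxyphenyl)-5,7-dihydroxy-3,4-dihydro-2H-chromen-3-yl 3,5-dihydroxy-4-methoxybenzoate, epicatechin 3-O-(4-O-methylgallate) | COc1c(O)cc(C(=O)O[C@@H]2Cc3c(O)cc(O)cc3O[C@@H]2c2ccc(O)c(O)c2)cc1O | target

**Totals**
Total step count: 3. Longest linear sequence: 3 steps (1 → 2 → 6 → 7); 3 enters at step 2.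

**Steps most likely to fail**

Step 2 (the proposed new step, highest risk). The axial, secondary 3-OH may react too slowly, so that neutral phenols or residual acid chloride chemistry dominate; 3 is also poorly soluble in MeCN-rich media. Stray phenolic esters are not fatal, because step 3 strips them, but low conversion at O3 is. The fallback is known chemistry, replacing pKa gating by phenol protection; it sets out from 3 and comes back at 6. Compound 3 is silylated on its four phenols only (TBSCl, imidazole, DMF, 0 °C → rt) to give 5,7,3′,4′-tetrakis-O-(tert-butyldimethylsilyl)-(−)-epicatechin F1. F1 is acylated at its one free hydroxyl with acid chloride 4 (made from 2 as in step 2) in pyridine/CH2Cl2 with cat. DMAP at 0 °C → rt, giving 5,7,3′,4′-tetrakis-O-(tert-butyldimethylsilyl)-(−)-epicatechin 3-O-(3,5-diacetoxy-4-methoxybenzoate) F2. Et3N·3HF in THF at rt then removes the four aryl silyl ethers without touching the acetates and returns 6.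

Step 3. Hydrazine could attack the 3-O-aroyl ester on longer exposure, or the basic medium could epimerise C2 or let the catechol oxidise. The fallback changes the unmasking from nucleophilic to hydrogenolytic; it sets out from 1 (with 3) and comes back at 7. Compound 1 is perbenzylated (BnBr, K2CO3, DMF, 60 °C) to benzyl 3,5-bis(benzyloxy)-4-methoxybenzoate F3, which is saponified (NaOH, THF/MeOH/H2O, 60 °C; then HCl) to 3,5-bis(benzyloxy)-4-methoxybenzoic acid F4. F4 is taken through the step 2 protocol: (COCl)2/cat. DMF gives 3,5-bis(benzyloxy)-4-methoxybenzoyl chloride F5, 1-methylimidazole gives 1-[3,5-bis(benzyloxy)-4-methoxybenzoyl]-3-methylimidazolium chloride F6, and 3 then gives (−)-epicatechin 3-O-[3,5-bis(benzyloxy)-4-methoxybenzoate] F7. Hydrogenolysis (H2 1 atm, Pd(OH)2/C, THF/MeOH, rt) under neutral conditions gives 7.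

Step 1 (lowest risk). The mixed anhydride of 1 could acylate a phenol of a second molecule and give depside oligomers, or its hydrolysis could be incomplete. The fallback masks the carboxyl first; it sets out from 1 and comes back at 2. Compound 1 is alkylated on the carboxylate only (BnBr 1.05 equiv, KHCO3, DMF, rt) to benzyl 3,5-dihydroxy-4-methoxybenzoate F8. F8 is acetylated (Ac2O, pyridine, rt) to benzyl 3,5-diacetoxy-4-methoxybenzoate F9, and hydrogenolysis (H2, Pd/C, EtOAc, rt) gives 2.

**Further compounds**
F1 | step 2 | 5,7,3′,4′-tetrakis-O-(tert-butyldimethylsilyl)-(−)-epicatechin | O[C@@H]1Cc2c(O[Si](C)(C)C(C)(C)C)cc(O[Si](C)(C)C(C)(C)C)cc2O[C@@H]1c1ccc(O[Si](C)(C)C(C)(C)C)c(O[Si](C)(C)C(C)(C)C)c1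
F2 | step 2 | 5,7,3′,4′-tetrakis-O-(tert-butyldimethylsilyl)-(−)-epicatechin 3-O-(3,5-diacetoxy-4-methoxybenzoate) | COc1c(OC(C)=O)cc(C(=O)O[C@@H]2Cc3c(O[Si](C)(C)C(C)(C)C)cc(O[Si](C)(C)C(C)(C)C)cc3O[C@@H]2c2ccc(O[Si](C)(C)C(C)(C)C)c(O[Si](C)(C)C(C)(C)C)c2)cc1OC(C)=O
F3 | step 3 | benzyl 3,5-bis(benzyloxy)-4-methoxybenzoate | COc1c(OCc2ccccc2)cc(C(=O)OCc2ccccc2)cc1OCc1ccccc1
F4 | step 3 | 3,5-bis(benzyloxy)-4-methoxybenzoic acid | COc1c(OCc2ccccc2)cc(C(=O)O)cc1OCc1ccccc1
F5 | step 3 | 3,5-bis(benzyloxy)-4-methoxybenzoyl chloride | COc1c(OCc2ccccc2)cc(C(Cl)=O)cc1OCc1ccccc1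
F6 | step 3 | 1-[3,5-bis(benzyloxy)-4-methoxybenzoyl]-3-methylimidazolium chloride | COc1c(OCc2ccccc2)cc(C(=O)[n+]2ccn(C)c2)cc1OCc1ccccc1.[Cl-]
F7 | step 3 | (−)-epicatechin 3-O-[3,5-bis(benzyloxy)-4-methoxybenzoate] | COc1c(OCc2ccccc2)cc(C(=O)O[C@@H]2Cc3c(O)cc(O)cc3O[C@@H]2c2ccc(O)c(O)c2)cc1OCc1ccccc1
F8 | step 1 | benzyl 3,5-dihydroxy-4-methoxybenzoate | COc1c(O)cc(C(=O)OCc2ccccc2)cc1O
F9 | step 1 | benzyl 3,5-diacetoxy-4-methoxybenzoate | COc1c(OC(C)=O)cc(C(=O)OCc2ccccc2)cc1OC(C)=O
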